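**Plan**
1. Retrosynthetic cuts: (a) the aryl–vinyl bond of the stilbene at C4 of the upper dihydrobenzofuran (Heck); (b) the C2–C3 bond of that ring (carbene C–H insertion) and the bond from C3 to ring A (ketone from an aryl Grignard reagent and a Weinreb amide); (c) in the lower dihydrobenzofuran, fused to the central resorcinol ring B, the O1–C2 bond, and behind it the C2–C3 and C3–C3a bonds of a spirocyclopropane (sulfur ylide) and the C2–C3a bond (Knoevenagel).
2. Enabling feature: in the lower unit C3a lies between the two oxygen-bearing carbons C4 and C7a of ring B, so ring B is a masked cyclohexane-1,3-dione with C3a as its C2, and C2 carries a para-oxygenated phenyl group. The C3a–C2 bond is therefore the polarised bond of a donor–acceptor cyclopropane (C3a, C2, C3) spiro-fused to the dione; its heterolysis and reclosure on oxygen expand the three-membered ring by C7a and O1 to the dihydrofuran.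
3. Forward order: alkylidene dione, then spirocyclopropane, then ring expansion to the lower dihydrofuran, then dehydrogenation to ring B, then diaryl ketone with ring A, then carbene insertion to the upper dihydrofuran, then Heck coupling to the stilbene, then debenzylation.
4. Stereochemistry: C3 of the lower unit comes from the ylide carbon of a C2-symmetric chiral sulfonium salt, and its C2 is relayed from C3 in the ring expansion (trans). C3 of the upper unit comes from Rh2(S-PTAD)4, and its C2 is set by acid equilibration to trans.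

Key step: step 4

Assumption: (2R,5R)-5 and Rh2(S-PTAD)4 are written as the antipodes expected to give 1R in 7 and 3S in 21, and if either induction runs the other way the mirror-image reagent is used with no other change; 5 is taken as purchasable (otherwise two steps from (2S,5S)-hexane-2,5-diol).

Shorthand in names: ArP = 4-(benzyloxy)phenyl; ArR = 3,5-bis(benzyloxy)phenyl; PBB = 4-(benzyloxy)benzyl; Bf = (2R,3R)-4-(benzyloxy)-3-ArR-2-ArP-2,3-dihydro-1-benzofuran-6-yl.

Step 1
Reactants: 1 methyl 3,5-dioxocyclohexane-1-carboxylate; 2 4-(benzyloxy)benzaldehyde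
Product: 3 methyl 4-[(ArP)methylidene]-3,5-dioxocyclohexane-1-carboxylate
Conditions: piperidine (0.1 equiv), AcOH (0.1 equiv), CH2Cl2, 4 Å molecular sieves, 0 °C; filtered and used crude at once
Reagents that add atoms: none
Why: Knoevenagel condensation at C2 of the cyclic 1,3-dione, in which the para-benzyloxy group makes 3 a push–pull alkene that should take up a second molecule of 1 more slowly than simpler arylidene diones; no stereocentre of the target is set.

Step 2
Reactants: 4 3,5-bis(benzyloxy)benzyl bromide; 5 (2R,5R)-2,5-dimethylthiolane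
Product: 6 (2R,5R)-1-[3,5-bis(benzyloxy)benzyl]-2,5-dimethylthiolan-1-ium tetrafluoroborate
Conditions: NaBF4 (excess), CH2Cl2/H2O, rt
Reagents that add atoms: sodium tetrafluoroborate ([Na+].F[B-](F)(F)F)
Why: SN2 S-alkylation of the sulfide by the benzylic bromide, driven by exchange of bromide for the non-nucleophilic tetrafluoroborate, and because the two faces of sulfur in the C2-symmetric sulfide are equivalent a single sulfonium salt should result.

Step 3
Reactants: 3 methyl 4-[(ArP)methylidene]-3,5-dioxocyclohexane-1-carboxylate; 6 (2R,5R)-1-[3,5-bis(benzyloxy)benzyl]-2,5-dimethylthiolan-1-ium tetrafluoroborate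
Product: 7 methyl (1R)-1-ArR-2-ArP-4,8-dioxospiro[2.5]octane-6-carboxylate (epimers at C2 and at C6)
Conditions: 6, LiN(SiMe3)2, THF, −78 °C; then 3, −78 to −20 °C; neutral work-up, filtration through basic alumina
Reagents that add atoms: none
Why: Sulfur-ylide cyclopropanation of an alkylidene 1,3-dicarbonyl compound (Corey–Chaykovsky type, Michael-initiated ring closure), in which the benzylide adds through the face left open by the trans-dimethylthiolane ring to the benzylidene carbon of 3 and the dione enolate carbon then displaces the sulfide in a 3-exo-tet SN2 step with inversion, so that the ylide carbon becomes C1 of 7 with R configuration while C2 and C6 form as epimer mixtures that are of no consequence later.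

Step 4
Reactants: 7 methyl (1R)-1-ArR-2-ArP-4,8-dioxospiro[2.5]octane-6-carboxylate
Product: 8 methyl (2R,3R)-3-ArR-2-ArP-4-oxo-2,3,4,5,6,7-hexahydro-1-benzofuran-6-carboxylate (2,3-trans; C6 epimers)
Conditions: Sc(OTf)3 (5 mol %), CH2Cl2, −20 °C to rt
Reagents that add atoms: none
Why: Sc(OTf)3 binds the 1,3-dione, and the bond of 7 between the spiro carbon C3 (acceptor, flanked by two carbonyl groups) and C2 (donor, bearing ArP) heterolyses to a scandium enolate and a para-alkoxybenzylic cation, which the enolate oxygen captures to give the 2,3-dihydrofuran. The closest known reaction type is the acid-catalysed Cloke–Wilson rearrangement of cyclohexane-1,3-dione-2-spirocyclopropanes to 2-aryl-tetrahydrobenzofuran-4-ones. The five-membered ring closes by attack of the enolate oxygen on the cationic carbon in a 5-(enolendo)-exo-trig mode (the cation written in its quinone-methide-like form); closure through the enolate carbon would only return the strained three-membered ring, so release of cyclopropane strain drives the change. The new stereocentre C2 of 8 is controlled by the adjacent C3, which undergoes no bond change and is carried over from C1 of 7: the cation closes anti to the 3-aryl group, and because ionisation of the product is reversible the trans isomer is also the thermodynamic one, so both C2 epimers of 7 converge. The selectivity needed is that of the bond that breaks (C3–C2, not C3–C1 of 7), and the substrate secures it because the para-alkoxy group stabilises a cation at C2 whereas the two meta-alkoxy groups of ArR disfavour a cation at C1. Which of the two carbonyl oxygens closes the ring only decides the configuration at C6, which disappears in step 5.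

Step 5
Reactants: 8 methyl (2R,3R)-3-ArR-2-ArP-4-oxo-2,3,4,5,6,7-hexahydro-1-benzofuran-6-carboxylate
Product: 10 methyl (2R,3R)-3-ArR-2-ArP-4-hydroxy-2,3-dihydro-1-benzofuran-6-carboxylate, via cyclohexadienone 9 (not isolated)
Conditions: LiN(i-Pr)2, THF, −78 °C; then N-tert-butylbenzenesulfinimidoyl chloride, −78 °C to rt
Reagents that add atoms: none
Why: Regiospecific ketone dehydrogenation, in which the kinetic lithium enolate at C5 is sulfenylated and the adduct loses the sulfenamide by syn elimination to the cross-conjugated dienone 9, which tautomerises to the aromatic ring B without touching the dihydrofuran stereocentres and with convergence of the C6 epimers.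

Step 6
Reactants: 10 methyl (2R,3R)-3-ArR-2-ArP-4-hydroxy-2,3-dihydro-1-benzofuran-6-carboxylate
Product: 11 methyl (2R,3R)-4-(benzyloxy)-3-ArR-2-ArP-2,3-dihydro-1-benzofuran-6-carboxylate
Conditions: BnBr, K2CO3, DMF, rt
Reagents that add atoms: benzyl bromide (BrCc1ccccc1)
Why: Williamson etherification of the new phenol, which masks the O–H bond before the Grignard and carbene steps.

Step 7
Reactants: 11 methyl (2R,3R)-4-(benzyloxy)-3-ArR-2-ArP-2,3-dihydro-1-benzofuran-6-carboxylate
Product: 12 (2R,3R)-4-(benzyloxy)-3-ArR-2-ArP-N-methoxy-N-methyl-2,3-dihydro-1-benzofuran-6-carboxamide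
Conditions: MeNH(OMe)·HCl, i-PrMgCl, THF, −20 °C
Reagents that add atoms: N,O-dimethylhydroxylamine hydrochloride (CNOC.Cl)
Why: Direct aminolysis of the methyl ester by the chloromagnesium amide of N,O-dimethylhydroxylamine gives the Weinreb amide, which takes up one aryl nucleophile only.

Step 8
Reactants: 13 5-bromobenzene-1,3-diol; 14 4-(benzyloxy)benzyl chloride
Product: 15 1-bromo-3,5-bis(PBB-oxy)benzene
Conditions: 14 (2.2 equiv in all), K2CO3 (3 equiv), DMF, 60 °C
Reagents that add atoms: 4-(benzyloxy)benzyl chloride, second equivalent of 14 (ClCc1ccc(OCc2ccccc2)cc1)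
Why: Double Williamson etherification in which each of the two phenoxide oxygens of 13 displaces chloride from one molecule of 14, after which the same PBB group serves as the carbene acceptor at the oxygen ortho to the future ketone and as a protecting group at the para oxygen.

Step 9
Reactants: 15 1-bromo-3,5-bis(PBB-oxy)benzene
Product: 16 1,2-dibromo-3,5-bis(PBB-oxy)benzene
Conditions: N-bromosuccinimide, MeCN, 0 °C
Reagents that add atoms: N-bromosuccinimide (O=C1CCC(=O)N1Br)
Why: Electrophilic bromination of the resorcinol diether ring para to one alkoxy group and ortho to the other, the position between the two bulky ethers being shielded and the anisole-type rings of the PBB groups far less activated.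

Step 10
Reactants: 16 1,2-dibromo-3,5-bis(PBB-oxy)benzene; 12 (2R,3R)-4-(benzyloxy)-3-ArR-2-ArP-N-methoxy-N-methyl-2,3-dihydro-1-benzofuran-6-carboxamide
Product: 18 [2-bromo-4,6-bis(PBB-oxy)phenyl](Bf)methanone, via arylmagnesium chloride 17 (not isolated)
Conditions: 16, i-PrMgCl·LiCl, THF, −40 to −20 °C; then 12, −20 to 0 °C; aqueous NH4Cl
Reagents that add atoms: isopropylmagnesium chloride–lithium chloride (CC(C)[Mg]Cl.[Li+].[Cl-]); its Mg and Cl stand in 17 only
Why: Bromine–magnesium exchange should take place at the bromine flanked by the alkoxy group (inductive and chelating stabilisation of the aryl anion), the ortho-bromoaryl Grignard reagent is kept cold to avoid aryne formation, and its addition to the Weinreb amide stops at the ketone through the magnesium chelate.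

Step 11
Reactants: 18 [2-bromo-4,6-bis(PBB-oxy)phenyl](Bf)methanone
Product: 19 [2-bromo-4,6-bis(PBB-oxy)phenyl](Bf)methanone hydrazone
Conditions: N2H4·H2O (large excess), AcOH (cat.), n-BuOH, 110 °C, sealed vessel
Reagents that add atoms: hydrazine hydrate (NN.O)
Why: Condensation to the N-unsubstituted hydrazone, for which the di-ortho-substituted ketone calls for excess hydrazine, acid catalysis and heat, conditions that the ethers and the aryl bromide tolerate.

Step 12
Reactants: 19 [2-bromo-4,6-bis(PBB-oxy)phenyl](Bf)methanone hydrazone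
Product: 21 (2R,3S)-4-bromo-2-ArP-3-Bf-6-(PBB-oxy)-2,3-dihydro-1-benzofuran (2,3-cis), via diazo compound 20 (not isolated)
Conditions: MnO2, CH2Cl2, 0 °C, filtration through Celite; then Rh2(S-PTAD)4 (1 mol %), CH2Cl2, 0 °C to rt
Reagents that add atoms: none
Why: Dehydrogenation of the hydrazone gives the diaryldiazomethane, whose dirhodium donor/donor carbene inserts into a C–H bond of the ortho O–CH2 group through a five-membered transition state (intramolecular carbene C–H insertion), Rh2(S-PTAD)4 selecting the carbene face and so fixing C3 as S, while the concerted insertion is expected to place the two new aryl groups cis.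

Step 13
Reactants: 21 (2R,3S)-4-bromo-2-ArP-3-Bf-6-(PBB-oxy)-2,3-dihydro-1-benzofuran
Product: 22 (2S,3S)-4-bromo-2-ArP-3-Bf-2,3-dihydro-1-benzofuran-6-ol (2,3-trans)
Conditions: CF3CO2H (10 vol %), 1,3,5-trimethoxybenzene, CH2Cl2, 0 °C
Reagents that add atoms: none
Why: The Brønsted acid ionises both para-alkoxybenzylic aryl ether bonds, so that the acyclic one at O6 is cleaved for good with capture of its cation by the scavenger, whereas the ring-opened cation at C2 recloses on the neighbouring phenol oxygen much faster than it meets the scavenger and settles in the more stable 2,3-trans arrangement, C3 and the already trans lower dihydrofuran being unchanged.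

Step 14
Reactants: 22 (2S,3S)-4-bromo-2-ArP-3-Bf-2,3-dihydro-1-benzofuran-6-ol; 23 1-(benzyloxy)-4-ethenylbenzene
Product: 24 (2S,3S)-2-ArP-4-[(E)-2-ArP-ethenyl]-3-Bf-2,3-dihydro-1-benzofuran-6-ol
Conditions: Pd(OAc)2 (5 mol %), P(t-Bu)3·HBF4 (10 mol %), K2CO3, DMF, 90 °C
Reagents that add atoms: none
Why: Heck reaction of the hindered, electron-rich aryl bromide under a bulky electron-rich phosphine, in which syn insertion of the styrene and syn β-hydride elimination give the E stilbene.

Step 15
Reactants: 24 (2S,3S)-2-ArP-4-[(E)-2-ArP-ethenyl]-3-Bf-2,3-dihydro-1-benzofuran-6-ol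
Product: 25 (2R,3R)-3-(3,5-dihydroxyphenyl)-6-{(2S,3S)-6-hydroxy-2-(4-hydroxyphenyl)-4-[(E)-2-(4-hydroxyphenyl)ethenyl]-2,3-dihydro-1-benzofuran-3-yl}-2-(4-hydroxyphenyl)-2,3-dihydro-1-benzofuran-4-ol (target)
Conditions: BCl3 (1 M in CH2Cl2, excess), pentamethylbenzene (excess), CH2Cl2, −78 °C; quench at −78 °C with CHCl3/MeOH, then aqueous NaHCO3
Reagents that add atoms: none
Why: Lewis-acid cleavage of the six aryl benzyl ethers at −78 °C with pentamethylbenzene as a non-basic trap for the benzyl cations, which avoids a Brønsted acid that could protonate the stilbene and should leave the four stereocentres as they are.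

**Compound list**
1 | methyl 3,5-dioxocyclohexane-1-carboxylate | COC(=O)C1CC(=O)CC(=O)C1 | starting material
2 | 4-(benzyloxy)benzaldehyde | O=Cc1ccc(OCc2ccccc2)cc1 | starting material
3 | methyl 4-[(ArP)methylidene]-3,5-dioxocyclohexane-1-carboxylate | COC(=O)C1CC(=O)C(=Cc2ccc(OCc3ccccc3)cc2)C(=O)C1 | intermediate
4 | 3,5-bis(benzyloxy)benzyl bromide | BrCc1cc(OCc2ccccc2)cc(OCc2ccccc2)c1 | starting material
5 | (2R,5R)-2,5-dimethylthiolane | C[C@@H]1CC[C@@H](C)S1 | starting material
6 | (2R,5R)-1-[3,5-bis(benzyloxy)benzyl]-2,5-dimethylthiolan-1-ium tetrafluoroborate | C[C@@H]1CC[C@@H](C)[S+]1Cc1cc(OCc2ccccc2)cc(OCc2ccccc2)c1.F[B-](F)(F)F | intermediate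
7 | methyl (1R)-1-ArR-2-ArP-4,8-dioxospiro[2.5]octane-6-carboxylate (epimers at C2 and C6) | COC(=O)C1CC(=O)C2(C(=O)C1)C(c1ccc(OCc3ccccc3)cc1)[C@@H]2c1cc(OCc2ccccc2)cc(OCc2ccccc2)c1 | intermediate
8 | methyl (2R,3R)-3-ArR-2-ArP-4-oxo-2,3,4,5,6,7-hexahydro-1-benzofuran-6-carboxylate (C6 epimers) | COC(=O)C1CC(=O)C2=C(C1)O[C@@H](c1ccc(OCc3ccccc3)cc1)[C@@H]2c1cc(OCc2ccccc2)cc(OCc2ccccc2)c1 | intermediate
9 | methyl (2R,3R)-3-ArR-2-ArP-4-oxo-2,3,4,7-tetrahydro-1-benzofuran-6-carboxylate | COC(=O)C1=CC(=O)C2=C(C1)O[C@@H](c1ccc(OCc3ccccc3)cc1)[C@@H]2c1cc(OCc2ccccc2)cc(OCc2ccccc2)c1 | intermediate (not isolated)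
10 | methyl (2R,3R)-3-ArR-2-ArP-4-hydroxy-2,3-dihydro-1-benzofuran-6-carboxylate | COC(=O)c1cc(O)c2c(c1)O[C@@H](c1ccc(OCc3ccccc3)cc1)[C@@H]2c1cc(OCc2ccccc2)cc(OCc2ccccc2)c1 | intermediate
11 | methyl (2R,3R)-4-(benzyloxy)-3-ArR-2-ArP-2,3-dihydro-1-benzofuran-6-carboxylate | COC(=O)c1cc(OCc2ccccc2)c2c(c1)O[C@@H](c1ccc(OCc3ccccc3)cc1)[C@@H]2c1cc(OCc2ccccc2)cc(OCc2ccccc2)c1 | intermediate
12 | (2R,3R)-4-(benzyloxy)-3-ArR-2-ArP-N-methoxy-N-methyl-2,3-dihydro-1-benzofuran-6-carboxamide | CON(C)C(=O)c1cc(OCc2ccccc2)c2c(c1)O[C@@H](c1ccc(OCc3ccccc3)cc1)[C@@H]2c1cc(OCc2ccccc2)cc(OCc2ccccc2)c1 | intermediate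
13 | 5-bromobenzene-1,3-diol | Oc1cc(O)cc(Br)c1 | starting material
14 | 4-(benzyloxy)benzyl chloride | ClCc1ccc(OCc2ccccc2)cc1 | starting material
15 | 1-bromo-3,5-bis(PBB-oxy)benzene | Brc1cc(OCc2ccc(OCc3ccccc3)cc2)cc(OCc2ccc(OCc3ccccc3)cc2)c1 | intermediate
16 | 1,2-dibromo-3,5-bis(PBB-oxy)benzene | Brc1cc(OCc2ccc(OCc3ccccc3)cc2)cc(OCc2ccc(OCc3ccccc3)cc2)c1Br | intermediate
17 | [2-bromo-4,6-bis(PBB-oxy)phenyl]magnesium chloride | Cl[Mg]c1c(Br)cc(OCc2ccc(OCc3ccccc3)cc2)cc1OCc1ccc(OCc2ccccc2)cc1 | intermediate (not isolated)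
18 | [2-bromo-4,6-bis(PBB-oxy)phenyl](Bf)methanone | O=C(c1c(Br)cc(OCc2ccc(OCc3ccccc3)cc2)cc1OCc1ccc(OCc2ccccc2)cc1)c1cc(OCc2ccccc2)c2c(c1)O[C@@H](c1ccc(OCc3ccccc3)cc1)[C@@H]2c1cc(OCc2ccccc2)cc(OCc2ccccc2)c1 | intermediate
19 | [2-bromo-4,6-bis(PBB-oxy)phenyl](Bf)methanone hydrazone | NN=C(c1c(Br)cc(OCc2ccc(OCc3ccccc3)cc2)cc1OCc1ccc(OCc2ccccc2)cc1)c1cc(OCc2ccccc2)c2c(c1)O[C@@H](c1ccc(OCc3ccccc3)cc1)[C@@H]2c1cc(OCc2ccccc2)cc(OCc2ccccc2)c1 | intermediate
20 | [2-bromo-4,6-bis(PBB-oxy)phenyl](Bf)diazomethane | [N-]=[N+]=C(c1c(Br)cc(OCc2ccc(OCc3ccccc3)cc2)cc1OCc1ccc(OCc2ccccc2)cc1)c1cc(OCc2ccccc2)c2c(c1)O[C@@H](c1ccc(OCc3ccccc3)cc1)[C@@H]2c1cc(OCc2ccccc2)cc(OCc2ccccc2)c1 | intermediate (not isolated)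
21 | (2R,3S)-4-bromo-2-ArP-3-Bf-6-(PBB-oxy)-2,3-dihydro-1-benzofuran (2,3-cis) | Brc1cc(OCc2ccc(OCc3ccccc3)cc2)cc2c1[C@H](c4cc(OCc5ccccc5)c5c(c4)O[C@@H](c4ccc(OCc6ccccc6)cc4)[C@@H]5c4cc(OCc5ccccc5)cc(OCc5ccccc5)c4)[C@H](c1ccc(OCc3ccccc3)cc1)O2 | intermediate
22 | (2S,3S)-4-bromo-2-ArP-3-Bf-2,3-dihydro-1-benzofuran-6-ol (2,3-trans) | Brc1cc(O)cc2c1[C@H](c4cc(OCc5ccccc5)c5c(c4)O[C@@H](c4ccc(OCc6ccccc6)cc4)[C@@H]5c4cc(OCc5ccccc5)cc(OCc5ccccc5)c4)[C@@H](c1ccc(OCc3ccccc3)cc1)O2 | intermediate
23 | 1-(benzyloxy)-4-ethenylbenzene | C=Cc1ccc(OCc2ccccc2)cc1 | starting material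
24 | (2S,3S)-2-ArP-4-[(E)-2-ArP-ethenyl]-3-Bf-2,3-dihydro-1-benzofuran-6-ol | c1ccccc1COc1ccc(/C=C/c2cc(O)cc3c2[C@H](c4cc(OCc5ccccc5)c5c(c4)O[C@@H](c4ccc(OCc6ccccc6)cc4)[C@@H]5c4cc(OCc5ccccc5)cc(OCc5ccccc5)c4)[C@@H](c4ccc(OCc5ccccc5)cc4)O3)cc1 | intermediate
25 | (2R,3R)-3-(3,5-dihydroxyphenyl)-6-{(2S,3S)-6-hydroxy-2-(4-hydroxyphenyl)-4-[(E)-2-(4-hydroxyphenyl)ethenyl]-2,3-dihydro-1-benzofuran-3-yl}-2-(4-hydroxyphenyl)-2,3-dihydro-1-benzofuran-4-ol | Oc1ccc(/C=C/c2cc(O)cc3c2[C@H](c2cc(O)c4c(c2)O[C@@H](c2ccc(O)cc2)[C@@H]4c2cc(O)cc(O)c2)[C@@H](c2ccc(O)cc2)O3)cc1 | target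

Total step count: 15. Longest linear sequence: 12 steps (1, 3 to 7, 10 to 15); steps 2 and 8 to 9 are side branches.

**Three steps most likely to fail**

Step 3. The benzylide may add with poor facial control, the betaine may close through enolate oxygen instead of carbon (which would give the regioisomeric dihydrofuran directly), or 3 may revert or take up a second dione before the ylide reaches it. The fallback replaces the ylide by a metal carbene and sets out from 1. Diazo transfer (4-acetamidobenzenesulfonyl azide, Et3N, MeCN) should give methyl 4-diazo-3,5-dioxocyclohexane-1-carboxylate F1. Decomposition of F1 with Rh2(S-NTTL)4 in the presence of commercial (E)-1,3-bis(benzyloxy)-5-{2-[4-(benzyloxy)phenyl]ethenyl}benzene F2 (tri-O-benzylresveratrol) transfers the diacylcarbene to the alkene under catalyst control of the alkene face. This should give the 1,2-trans member of 7, where the fallback comes back to the route.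

Step 11. The carbonyl group, shielded by the ortho bromine and the ortho ether, may fail to condense, or the hydrazone may be too impure for the carbene step. The fallback exchanges the carbene insertion for an o-quinone methide annulation and sets out from 18. MgBr2·OEt2 should remove, by chelation, only the PBB ether ortho to the carbonyl group and give (Bf)[2-bromo-6-hydroxy-4-(PBB-oxy)phenyl]methanone F3. NaBH4 then gives (Bf)[2-bromo-6-hydroxy-4-(PBB-oxy)phenyl]methanol F4. With Cs2CO3 in warm toluene F4 should lose water to its o-quinone methide, which is intercepted by the benzylide of 1-(PBB)-trans-2,5-dimethylthiolan-1-ium tetrafluoroborate F5 (made from 14 and trans-2,5-dimethylthiolane F9 as in step 2, using the enantiomer that gives F6) in a trans-selective [4+1] annulation. After chromatographic removal of any cis isomer this gives (2S,3S)-4-bromo-2-ArP-3-Bf-6-(PBB-oxy)-2,3-dihydro-1-benzofuran F6. Treatment of F6 as in step 13 removes the remaining PBB ether, and the fallback comes back at 22, so step 12 is bypassed as well.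

Step 15. BCl3 may open the benzylic C2–O bonds of the two dihydrofurans with capture of the cations by the scavenger, or acid set free during the quench may protonate the stilbene and start a Friedel–Crafts closure onto ring B. The fallback removes the benzyl groups before the stilbene exists and ends with mild base; it sets out from 22. BCl3 and pentamethylbenzene at −78 °C should give (2S,3S)-4-bromo-3-[(2R,3R)-3-(3,5-dihydroxyphenyl)-4-hydroxy-2-(4-hydroxyphenyl)-2,3-dihydro-1-benzofuran-6-yl]-2-(4-hydroxyphenyl)-2,3-dihydro-1-benzofuran-6-ol F7. Heck coupling of F7 with commercial 4-acetoxystyrene (Pd(OAc)2, P(o-tol)3, Et3N, DMF, 90 °C) should give the monoacetate 4-[(E)-2-{(2S,3S)-3-[(2R,3R)-3-(3,5-dihydroxyphenyl)-4-hydroxy-2-(4-hydroxyphenyl)-2,3-dihydro-1-benzofuran-6-yl]-6-hydroxy-2-(4-hydroxyphenyl)-2,3-dihydro-1-benzofuran-4-yl}ethenyl]phenyl acetate F8. Methanolysis of F8 (K2CO3, MeOH, 0 °C, under argon) brings the fallback back at 25.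

**Further compounds**
F1 | step 3 | methyl 4-diazo-3,5-dioxocyclohexane-1-carboxylate | COC(=O)C1CC(=O)C(=[N+]=[N-])C(=O)C1
F2 | step 3 | (E)-1,3-bis(benzyloxy)-5-{2-[4-(benzyloxy)phenyl]ethenyl}benzene | c1ccccc1COc1ccc(/C=C/c2cc(OCc3ccccc3)cc(OCc3ccccc3)c2)cc1
F3 | step 11 | (Bf)[2-bromo-6-hydroxy-4-(PBB-oxy)phenyl]methanone | O=C(c1c(Br)cc(OCc2ccc(OCc3ccccc3)cc2)cc1O)c1cc(OCc2ccccc2)c2c(c1)O[C@@H](c1ccc(OCc3ccccc3)cc1)[C@@H]2c1cc(OCc2ccccc2)cc(OCc2ccccc2)c1
F4 | step 11 | (Bf)[2-bromo-6-hydroxy-4-(PBB-oxy)phenyl]methanol (carbinol epimers) | OC(c1c(Br)cc(OCc2ccc(OCc3ccccc3)cc2)cc1O)c1cc(OCc2ccccc2)c2c(c1)O[C@@H](c1ccc(OCc3ccccc3)cc1)[C@@H]2c1cc(OCc2ccccc2)cc(OCc2ccccc2)c1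
F5 | step 11 | 1-(PBB)-trans-2,5-dimethylthiolan-1-ium tetrafluoroborate | CC1CCC(C)[S+]1Cc1ccc(OCc2ccccc2)cc1.F[B-](F)(F)F
F6 | step 11 | (2S,3S)-4-bromo-2-ArP-3-Bf-6-(PBB-oxy)-2,3-dihydro-1-benzofuran | Brc1cc(OCc2ccc(OCc3ccccc3)cc2)cc2c1[C@H](c4cc(OCc5ccccc5)c5c(c4)O[C@@H](c4ccc(OCc6ccccc6)cc4)[C@@H]5c4cc(OCc5ccccc5)cc(OCc5ccccc5)c4)[C@@H](c1ccc(OCc3ccccc3)cc1)O2
F7 | step 15 | (2S,3S)-4-bromo-3-[(2R,3R)-3-(3,5-dihydroxyphenyl)-4-hydroxy-2-(4-hydroxyphenyl)-2,3-dihydro-1-benzofuran-6-yl]-2-(4-hydroxyphenyl)-2,3-dihydro-1-benzofuran-6-ol | Brc1cc(O)cc2c1[C@H](c4cc(O)c5c(c4)O[C@@H](c4ccc(O)cc4)[C@@H]5c4cc(O)cc(O)c4)[C@@H](c1ccc(O)cc1)O2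
F8 | step 15 | 4-[(E)-2-{(2S,3S)-3-[(2R,3R)-3-(3,5-dihydroxyphenyl)-4-hydroxy-2-(4-hydroxyphenyl)-2,3-dihydro-1-benzofuran-6-yl]-6-hydroxy-2-(4-hydroxyphenyl)-2,3-dihydro-1-benzofuran-4-yl}ethenyl]phenyl acetate | CC(=O)Oc1ccc(/C=C/c2cc(O)cc3c2[C@H](c2cc(O)c4c(c2)O[C@@H](c2ccc(O)cc2)[C@@H]4c2cc(O)cc(O)c2)[C@@H](c2ccc(O)cc2)O3)cc1
F9 | step 11 | trans-2,5-dimethylthiolane (one enantiomer, purchased or made from enantiopure hexane-2,5-diol; hand of F5 and F9 not drawn) | CC1CCC(C)S1
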